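Numbering (longipinane, used throughout): C1 ketone C, C2 =CH, C3 =C(CH3), C4 allylic bridgehead CH, C5 cyclobutane CH that carries C6, C6 quaternary C (CH3, CH2O), C7 CH–OAc, C8/C9 CH2, C10 quaternary cyclobutane C (CH3), C11 bridgehead CH next to C1.
Cuts: both ester C–O bonds; the enone is traced back by a 1,3-carbonyl transposition to a C3 ketone; then C4–C5 and C10–CH3 are cut together, opening the cyclobutane C4–C5–C11–C10 to a ring-fusion cyclohexenone with a C5 sulfonate; the cyclohexenone goes back to an anisole, and the aryl–C5(=O) bond to an aryllithium plus ester.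
What makes the key event possible: C10 and C4 are the β- and α-carbons of a six-ring ketone placed at C3, and C5 sits 1,3 to C4 across the C10–C11 ring fusion with an oxygen that can leave; O-alkylation would need a bridgehead enol ether, so only C–C closure is open.
Forward ring order: arene (bought) → benzo-fused seven-membered ring (Parham acylation) → arene dearomatised to the six-membered enone (Birch) → cyclobutane last (conjugate methylation, then 4-exo-tet enolate alkylation).
Stereochemistry: C7 from a Noyori hydrogenation; C6 by chelate-controlled methylation relative to C7; the C5 carbinol by hydride anti to the angular C6 methyl (inverted in the key step); C11 by ring-fusion equilibration; C10 and C4 in the key step.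

Key step: step 11

Assumption: 3-(2-bromo-5-methoxyphenyl)propanoic acid and angelic acid are bought. In the chain compounds 3–10 the pentanoate carbons C1–C5 become C5–C9; from compound 11 on, atoms carry the longipinane numbers of the target.

Step 1
Reactants: 1 3-(2-bromo-5-methoxyphenyl)propanoic acid; 2 potassium methyl malonate
Product: 3 methyl 5-(2-bromo-5-methoxyphenyl)-3-oxopentanoate
Conditions: CDI, THF, rt; then 2, MgCl2, Et3N, MeCN, rt → 45 °C; aq. HCl
Reagents that add atoms: potassium methyl malonate (2), COC(=O)CC(=O)[O-].[K+]
Why: The acyl imidazole of 1 C-acylates the magnesium enolate of the malonate half-ester and the adduct loses CO2 (Masamune–Brooks β-keto ester synthesis), which tolerates the aryl bromide.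

Step 2
Reactants: 3 β-keto ester
Product: 4 methyl (3R)-5-(2-bromo-5-methoxyphenyl)-3-hydroxypentanoate
Conditions: H2 (50 bar), RuCl2[(R)-BINAP] (0.5 mol %), MeOH, 50 °C
Reagents that add atoms: none
Why: Noyori asymmetric hydrogenation of a 3-oxoalkanoate: the (R)-BINAP–ruthenium catalyst binds the keto ester as a chelate and delivers hydrogen to the face that gives the (3R)-alcohol, which becomes C7; the aryl bromide is inert to this catalyst.

Step 3
Reactants: 4 hydroxy ester; 5 formaldehyde
Product: 6 methyl (2R,3R)-5-(2-bromo-5-methoxyphenyl)-3-hydroxy-2-(hydroxymethyl)pentanoate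
Conditions: LDA (2.3 equiv), THF, −78 → −30 °C; then CH2O (g), −78 °C; H2O
Reagents that add atoms: formaldehyde (5), C=O
Why: Fráter–Seebach aldol: the chelated dilithio derivative of the β-hydroxy ester adds to monomeric formaldehyde anti to the C3 side chain; the C2 configuration formed here is erased in step 4, so only the added carbon matters.

Step 4
Reactants: 6 diol ester; 7 iodomethane
Product: 8 methyl (2S,3R)-5-(2-bromo-5-methoxyphenyl)-3-hydroxy-2-(hydroxymethyl)-2-methylpentanoate
Conditions: LDA (3.4 equiv), THF/DMPU, −78 → −30 °C; then MeI, −78 → −40 °C; H2O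
Reagents that add atoms: iodomethane (7), CI
Why: Fráter–Seebach alkylation at the trilithio stage: the hydroxymethyl group is present as its alkoxide, so the enolate has no β-leaving group, and iodomethane attacks the lithium-chelated enolate on the face opposite the C3 side chain, fixing the quaternary centre (future C6) relative to C7.

Step 5
Reactants: 8 quaternary diol ester; 9 2,2-dimethoxypropane
Product: 10 methyl (4R,5S)-4-[2-(2-bromo-5-methoxyphenyl)ethyl]-2,2,5-trimethyl-1,3-dioxane-5-carboxylate
Conditions: Me2C(OMe)2, PPTS (cat.), CH2Cl2, rt
Reagents that add atoms: 2,2-dimethoxypropane (9), COC(C)(C)OC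
Why: Acid-catalysed transketalisation protects the 1,3-diol as a 1,3-dioxane whose chair carries the side chain and the ester equatorial and the methyl axial, and sets these two oxygens apart from the one still to be made at C5.

Step 6
Reactants: 10 dioxane ester
Product: 11 aryl ketone
Conditions: t-BuLi (2.1 equiv), THF, −100 → −78 °C, then −40 °C; H2O
Reagents that add atoms: none
Why: Parham cyclisation: bromine–lithium exchange at −100 °C is faster than attack of t-BuLi on the neopentyl ester, and the aryllithium, held close by the equatorial side chain, acylates itself to close the seven-membered ring; the tetrahedral adduct should persist until the quench, so no second addition is expected.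

Step 7
Reactants: 11 aryl ketone
Product: 12 benzylic alcohol
Conditions: NaBH4, MeOH/THF, 0 °C → rt
Reagents that add atoms: none
Why: Hydride reduction under steric approach control: the angular C6 methyl is axial on the seven-membered ring and blocks its own face, so hydride should enter from the other side and leave the 5-OH cis to that methyl and to O-7, the arrangement that later puts the leaving group anti to the incoming C4.

Step 8
Reactants: 12 benzylic alcohol
Product: 13 dienol ether
Conditions: Li, NH3(l), THF, t-BuOH, −78 °C; isoprene, then MeOH
Reagents that add atoms: none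
Why: Birch reduction of a 3,4-dialkylanisole gives the 1-methoxy-1,4-diene that keeps the two ring-fusion carbons as a tetrasubstituted alkene; the benzylic oxygen sits para to the methoxy group and is carried as its lithium alkoxide, which should resist C–O cleavage, and the acetonide is inert.

Step 9
Reactants: 13 dienol ether; 14 water
Product: 16 hydroxy enone, via β,γ-unsaturated ketone 15 (not isolated)
Conditions: (CO2H)2, THF/H2O, 0 °C → rt; then DBU (0.2 equiv), CH2Cl2, rt
Reagents that add atoms: water (14), O
Why: Mild acid hydrolyses the enol ether without touching the dioxane, and DBU moves the alkene into conjugation through the dienolate, which also equilibrates the new C11 hydrogen towards the isomer with C1, O-5, the C6 CH2O arm and O-7 all equatorial on the cycloheptane, that is H-11 cis to the 5-OH.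

Step 10
Reactants: 16 hydroxy enone; 17 methanesulfonyl chloride
Product: 18 enone mesylate
Conditions: MsCl, Et3N, CH2Cl2, −20 → 0 °C
Reagents that add atoms: methanesulfonyl chloride (17), CS(Cl)(=O)=O
Why: Sulfonylation through sulfene converts the hindered secondary alcohol into the mesylate with retention, and the amine base is too weak to trigger loss of the mesylate through the dienolate.

Step 11
Reactants: 18 enone mesylate; 19 methyllithium
Product: 21 tricyclic ketone, via lithium enolate 20 (not isolated)
Conditions: Me2CuLi (1.5 equiv, prepared in the flask from MeLi and CuBr·SMe2), Et2O, −40 → 0 °C; then THF/HMPA, 0.01 M, 0 → 25 °C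
Reagents that add atoms: methyllithium (19), [Li]C; lithium dimethylcuprate, [Li+].C[Cu-]C
Why: Me2CuLi, formed from methyllithium and CuBr·SMe2, adds its methyl to the β-carbon C10 of the ring-fusion enone and so generates, regiospecifically and without a proton source, the C3–C4 lithium enolate 20, whose carbon C4 then displaces the C5 mesylate from the rear once HMPA is added. The closest known reaction types are angular methylation of ring-fusion cyclohexenones by cuprates and closure of bicyclo[3.1.1]heptanone cyclobutanes by intramolecular alkylation of a ketone enolate with a 1,3-placed sulfonate, run here in one flask as a Michael-initiated ring closure. The cyclobutane closes in the 4-exo-tet mode. C10 is set by the cuprate entering trans to the C11–C5 ring bond (cis ring fusion, CH3 cis to H-11), C4 can only bond on the face held by the C10–C11 tether, and C5 is set by inversion of the mesylate whose configuration came from step 7. The step needs C- over O-alkylation (O-alkylation would give a bridgehead enol ether), the C4 and not the C2 enolate (fixed by the conjugate addition as long as no proton transfer occurs, hence excess cuprate and high dilution) and substitution over elimination (C6 is quaternary and H-11 is syn to the leaving group).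

Step 12
Reactants: 21 tricyclic ketone
Product: 23 tricyclic enone, via trimethylsilyl enol ether 22 (not isolated)
Conditions: LDA, THF, −78 °C; TMSCl; then Pd(OAc)2 (1.1 equiv), MeCN, rt
Reagents that add atoms: none
Why: Saegusa–Ito oxidation: the bridgehead C4 cannot enolise, so LDA/TMSCl gives only the C2–C3 silyl enol ether, which Pd(OAc)2 dehydrogenates to the C1=C2 enone.

Step 13
Reactants: 23 tricyclic enone; 19 methyllithium
Product: 24 tertiary allylic alcohol
Conditions: MeLi, Et2O/THF, −78 °C; H2O
Reagents that add atoms: methyllithium (19), [Li]C
Why: 1,2-Addition of methyllithium to the enone brings in the future C3 methyl from the face of the three-carbon bridge that lies under the C5 bridge and away from the methyl of the C10 bridge; the carbinol configuration is lost in step 14, so either epimer serves.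

Step 14
Reactants: 24 tertiary allylic alcohol
Product: 25 methyl enone acetonide
Conditions: PCC, NaOAc, 4 Å MS, CH2Cl2, rt
Reagents that add atoms: none
Why: Babler–Dauben oxidative transposition: the chromate ester of the tertiary allylic alcohol undergoes [3,3] shift to C1 and is oxidised there, moving the carbonyl to C1 and leaving the methyl on C3 of the new enone, as in the pin-3-en-2-ol to verbenone change.

Step 15
Reactants: 25 methyl enone acetonide
Product: 26 enone diol
Conditions: AcOH/H2O (4:1), 40 °C
Reagents that add atoms: none
Why: Aqueous acetic acid hydrolyses the 1,3-dioxane acetal (acetal hydrolysis), while the enone and the cyclobutane, which carry no ionisable allylic oxygen, should be left alone.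

Step 16
Reactants: 26 enone diol; 27 angelic acid
Product: 28 primary angelate
Conditions: 27, 2,4,6-trichlorobenzoyl chloride, Et3N, toluene, rt; then 26, toluene, 50 °C
Reagents that add atoms: angelic acid (27), C/C=C(/C)C(=O)O
Why: Yamaguchi esterification: the mixed 2,4,6-trichlorobenzoic anhydride should acylate the primary neopentyl alcohol much faster than the hindered secondary C7 alcohol, and the DMAP-free, moderate-temperature protocol is chosen to keep the Z (angelate) geometry.

Step 17
Reactants: 28 primary angelate; 29 acetic anhydride
Product: 30 target
Conditions: Ac2O, pyridine, DMAP (cat.), CH2Cl2, rt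
Reagents that add atoms: acetic anhydride (29), CC(=O)OC(C)=O
Why: DMAP-catalysed acetylation of the remaining hindered secondary alcohol completes the target without touching the angelate or the enone.

Compound list
1 | 3-(2-bromo-5-methoxyphenyl)propanoic acid | OC(=O)CCc1cc(OC)ccc1Br | starting material
2 | potassium methyl malonate | COC(=O)CC(=O)[O-].[K+] | starting material
3 | methyl 5-(2-bromo-5-methoxyphenyl)-3-oxopentanoate | COC(=O)CC(=O)CCc1cc(OC)ccc1Br | intermediate
4 | methyl (3R)-5-(2-bromo-5-methoxyphenyl)-3-hydroxypentanoate | COC(=O)C[C@H](O)CCc1cc(OC)ccc1Br | intermediate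
5 | formaldehyde | C=O | starting material
6 | methyl (2R,3R)-5-(2-bromo-5-methoxyphenyl)-3-hydroxy-2-(hydroxymethyl)pentanoate | COC(=O)[C@H](CO)[C@H](O)CCc1cc(OC)ccc1Br | intermediate
7 | iodomethane | CI | starting material
8 | methyl (2S,3R)-5-(2-bromo-5-methoxyphenyl)-3-hydroxy-2-(hydroxymethyl)-2-methylpentanoate | COC(=O)[C@@](C)(CO)[C@H](O)CCc1cc(OC)ccc1Br | intermediate
9 | 2,2-dimethoxypropane | COC(C)(C)OC | starting material
10 | methyl (4R,5S)-4-[2-(2-bromo-5-methoxyphenyl)ethyl]-2,2,5-trimethyl-1,3-dioxane-5-carboxylate (side chain and ester equatorial, 5-methyl axial) | COC(=O)[C@@]1(C)COC(C)(C)O[C@@H]1CCc1cc(OC)ccc1Br | intermediate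
11 | aryl ketone: benzo-fused cycloheptanone with C5 ketone, anisole ring (OMe on C3), (6S,7R); O-7 and the C6 CH2O tied as acetonide (dioxane trans-fused, C6 methyl axial) | CC1(C)OC[C@]2(C)C(=O)c3ccc(OC)cc3CC[C@H]2O1 | intermediate
12 | benzylic alcohol (5S,6R,7R): 5-OH cis to the C6 methyl and to O-7; acetonide as in 11 | CC1(C)OC[C@]2(C)[C@@H](O)c3ccc(OC)cc3CC[C@H]2O1 | intermediate
13 | dienol ether: 1,4-dihydro derivative of 12 (C2=C3 methyl enol ether with OMe on C3, C10=C11 tetrasubstituted alkene, C1 and C4 CH2) | CC1(C)OC[C@]2(C)[C@@H](O)C3=C(CC(OC)=CC3)CC[C@H]2O1 | intermediate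
14 | water | O | starting material
15 | β,γ-unsaturated ketone (C3 ketone, C10=C11 alkene), 5-OH and acetonide as in 12 | CC1(C)OC[C@]2(C)[C@@H](O)C3=C(CC(=O)CC3)CC[C@H]2O1 | intermediate
16 | hydroxy enone: C3 ketone conjugated with C4=C10, H-11 cis to the 5-OH; 5-OH, C6 methyl and O-7 on one face; acetonide on O-7/CH2O | CC1(C)OC[C@]2(C)[C@@H](O)[C@@H]3CCC(=O)C=C3CC[C@H]2O1 | intermediate
17 | methanesulfonyl chloride | CS(Cl)(=O)=O | starting material
18 | enone mesylate: 5-O-methanesulfonate of 16 | CC1(C)OC[C@]2(C)[C@@H](OS(C)(=O)=O)[C@@H]3CCC(=O)C=C3CC[C@H]2O1 | intermediate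
19 | methyllithium | [Li]C | starting material
20 | lithium enolate (C3–C4 enolate, C10 methyl cis to H-11, C5 mesylate intact) | CC1(C)OC[C@]2(C)[C@@H](OS(C)(=O)=O)[C@@H]3CCC([O-])=C[C@]3(C)CC[C@H]2O1.[Li+] | intermediate
21 | tricyclic ketone: longipinane skeleton without the C3 methyl, C3 ketone, C1 and C2 CH2, ring stereocentres as in the target, acetonide on O-7/CH2O | CC1(C)OC[C@]2(C)[C@@H]3[C@H]4C(=O)CC[C@@H]3[C@@]4(C)CC[C@H]2O1 | intermediate
22 | trimethylsilyl enol ether of 21 (C2=C3, OSiMe3 on C3) | CC1(C)OC[C@]2(C)[C@@H]3[C@H]4C(O[Si](C)(C)C)=CC[C@@H]3[C@@]4(C)CC[C@H]2O1 | intermediate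
23 | tricyclic enone: C3 ketone, C1=C2 alkene, otherwise as 21 | CC1(C)OC[C@]2(C)[C@@H]3[C@H]4C(=O)C=C[C@@H]3[C@@]4(C)CC[C@H]2O1 | intermediate
24 | tertiary allylic alcohol: 3-methyl-3-hydroxy, C1=C2 alkene; new methyl on the face towards the C5 bridge (expected epimer, either serves) | CC1(C)OC[C@]2(C)[C@@H]3[C@H]4[C@](C)(O)C=C[C@@H]3[C@@]4(C)CC[C@H]2O1 | intermediate
25 | methyl enone acetonide: target skeleton (C1 ketone, C2=C3 with C3 methyl), O-7/CH2O as acetonide | CC1(C)OC[C@]2(C)[C@@H]3[C@H]4C(C)=CC(=O)[C@@H]3[C@@]4(C)CC[C@H]2O1 | intermediate
26 | enone diol: 7-hydroxy-6-(hydroxymethyl)longipin-2-en-1-one, configuration of the target | OC[C@]1(C)[C@@H]2[C@H]3C(C)=CC(=O)[C@@H]2[C@@]3(C)CC[C@H]1O | intermediate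
27 | angelic acid, (Z)-2-methylbut-2-enoic acid | C/C=C(/C)C(=O)O | starting material
28 | primary angelate: 6-(angeloyloxymethyl)-7-hydroxylongipin-2-en-1-one | C/C=C(/C)C(=O)OC[C@]1(C)[C@@H]2[C@H]3C(C)=CC(=O)[C@@H]2[C@@]3(C)CC[C@H]1O | intermediate
29 | acetic anhydride | CC(=O)OC(C)=O | starting material
30 | target: (4S,5R,6S,7R,10S,11S)-7-acetoxy-6-(angeloyloxymethyl)longipin-2-en-1-one | C/C=C(/C)C(=O)OC[C@]1(C)[C@@H]2[C@H]3C(C)=CC(=O)[C@@H]2[C@@]3(C)CC[C@H]1OC(C)=O | target

Total step count: 17. Longest linear sequence: 17 steps (from 1; the route is fully linear).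

Steps most likely to fail

Step 11. The copper/lithium enolate may be too poor a nucleophile for the neopentyl-type secondary mesylate, so that proton transfer from ketone already formed moves the enolate to C2 before the ring closes, or the enolate is simply recovered as uncyclised ketone. The fallback separates the two events and changes the enolate. It sets out from 18, which is treated with Me2CuLi in the presence of TMSCl to give the regiodefined trimethylsilyl enol ether F1, isolated. F1 is then opened with anhydrous benzyltrimethylammonium fluoride in THF at high dilution (fluoride-promoted regiospecific alkylation of silyl enol ethers). The metal-free ammonium enolate is far more nucleophilic, cannot equilibrate before it forms, and should close the cyclobutane to give 21, where the route is rejoined.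

Step 6. After bromine–lithium exchange the aryllithium may be protonated or react between molecules faster than it closes the seven-membered ring onto the hindered ester. The fallback uses a more electrophilic, less hindered carbonyl. It sets out from 10, which is reduced with DIBAL-H (CH2Cl2, −78 °C) to the aldehyde F2. Bromine–lithium exchange on F2 (t-BuLi, THF, −100 °C) should outrun addition of t-BuLi to the hindered α-quaternary aldehyde; fast intramolecular addition of the aryllithium to the aldehyde then gives the ring-closed benzylic alcohols F3 as a mixture of C5 epimers. Dess–Martin oxidation of F3 gives ketone 11, where the route is rejoined and step 7 sets C5.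

Step 4. The trilithio species may not stay in the C3-alkoxide chelate (the primary alkoxide can compete for lithium), which would erode the facial selectivity of the methylation and give the C2 epimer.

Further compounds
F1 | step 11 | trimethylsilyl enol ether of the conjugate adduct (C3–C4 enol ether, C10 methyl cis to H-11, C5 mesylate) | CC1(C)OC[C@]2(C)[C@@H](OS(C)(=O)=O)[C@@H]3CCC(O[Si](C)(C)C)=C[C@]3(C)CC[C@H]2O1
F2 | step 6 | (4R,5S)-4-[2-(2-bromo-5-methoxyphenyl)ethyl]-2,2,5-trimethyl-1,3-dioxane-5-carbaldehyde | O=C[C@@]1(C)COC(C)(C)O[C@@H]1CCc1cc(OC)ccc1Br
F3 | step 6 | benzylic alcohols, both C5 epimers of 12 | CC1(C)OC[C@]2(C)C(O)c3ccc(OC)cc3CC[C@H]2O1
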